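## Plan

- **Feature:** in the 7-oxabicyclo[2.2.1]heptane (C1 = bridgehead with CH3; C2 = CH with chain A, CH2CH2C(CH3)(OH)CH=CH2; C3 = quaternary C with CH3 and chain B, CH2CH2CHBrC(CH3)2Cl; C4 = bridgehead CH; C5; C6; O7) only C2–C3 and C1–O7 are ring bonds of an otherwise linear head-to-tail tetraprenyl chain. C3/C4 correspond to a trisubstituted epoxide and C1/C2 to an (E)-trisubstituted alkene, placed so that one cation cascade can close both rings.
- **Cuts:** first C–Cl and C–Br (chain B back to a prenyl alkene) and the carbinol O–H (silyl ether); then C2–C3 and C1–O7 together, giving an acyclic (6E,10S,11S)-10,11-epoxy diene; then the C8–C9 single bond of that chain, giving a linalool-derived allylic sulfone and an epoxygeraniol-derived iodide.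
- **Forward:** the two C10 halves are joined by sulfone alkylation and desulfonylation; one Lewis-acid step forms the carbocycle (C2–C3) and, directly after it, the oxolane bridge (C1–O7); chain B is converted by epoxidation, bromide opening and deoxychlorination; the silyl ether is removed last.
- **Stereochemistry:** carbinol centre from (S)-linalool; C4 and (with inversion) C3 from the Sharpless epoxide of geraniol; C2 from the (E) alkene in a chair transition state; C1 from the geometry of the bridge; CHBr from a reagent-controlled Shi epoxidation followed by SN2 opening.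

Key step: step 9

Remark: commercial (S)-(+)-linalool is taken as enantiomerically pure; locants C1–C6/O7 refer to the bicycle as defined above, and C1–C16 in the acyclic intermediates follow the geranyllinalool chain (C1 = vinyl CH2).

## Route

**Step 1**
Reactants: 1 (S)-linalool
Product: 2 (3S)-3,7-dimethyl-3-(triethylsilyloxy)octa-1,6-diene
Conditions: TESOTf, 2,6-lutidine, CH2Cl2, −78 → 0 °C
Reagents that add atoms: triethylsilyl trifluoromethanesulfonate, `CC[Si](CC)(CC)OS(=O)(=O)C(F)(F)F`
Why: Silylation of a hindered tertiary alcohol with a silyl triflate and a hindered pyridine base is standard O-silyl protection, and it masks the only hydroxyl before the oxidation, carbanion and Lewis-acid steps without touching the stereocentre.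

**Step 2**
Reactants: 2 (3S)-3,7-dimethyl-3-(triethylsilyloxy)octa-1,6-diene
Product: 3 (2E,6S)-2,6-dimethyl-6-(triethylsilyloxy)octa-2,7-dien-1-ol
Conditions: SeO2 (0.3 equiv), t-BuOOH, CH2Cl2, 0 °C → rt
Reagents that add atoms: selenium dioxide, `O=[Se]=O` (oxygen donor, regenerated by tert-butyl hydroperoxide, `CC(C)(C)OO`)
Why: The catalytic Riley allylic oxidation (ene reaction, then [2,3]-sigmatropic shift) should hydroxylate the (E)-methyl group of the prenyl terminus selectively, while the vinyl group has no allylic hydrogen and stays untouched.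

**Step 3**
Reactants: 3 (2E,6S)-2,6-dimethyl-6-(triethylsilyloxy)octa-2,7-dien-1-ol
Product: 4 (2E,6S)-1-bromo-2,6-dimethyl-6-(triethylsilyloxy)octa-2,7-diene
Conditions: CBr4, PPh3, CH2Cl2, 0 °C
Reagents that add atoms: carbon tetrabromide, `BrC(Br)(Br)Br`
Why: The Appel reaction converts the primary allylic alcohol into the bromide by SN2 displacement of an oxyphosphonium ion under nearly neutral conditions, so the (E) alkene and the silyl ether should be kept.

**Step 4**
Reactants: 4 (2E,6S)-1-bromo-2,6-dimethyl-6-(triethylsilyloxy)octa-2,7-diene
Product: 5 (2E,6S)-2,6-dimethyl-1-(phenylsulfonyl)-6-(triethylsilyloxy)octa-2,7-diene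
Conditions: PhSO2Na, DMF, rt
Reagents that add atoms: sodium benzenesulfinate, `[Na+].[O-]S(=O)c1ccccc1`
Why: S-alkylation of the sulfinate by a primary allylic bromide (SN2) should give the allylic sulfone needed as a carbanion precursor with the (E) geometry retained.

**Step 5**
Reactants: 6 geraniol
Product: 7 (2S,3S)-2,3-epoxygeraniol
Conditions: Ti(OiPr)4 (5 mol%), L-(+)-diethyl tartrate (7 mol%), t-BuOOH, 4 Å molecular sieves, CH2Cl2, −20 °C
Reagents that add atoms: tert-butyl hydroperoxide, `CC(C)(C)OO`
Why: The Sharpless asymmetric epoxidation delivers oxygen only to the allylic-alcohol alkene, and the L-(+)-tartrate ligand sets both epoxide centres as 2S,3S (the later C4 and, before inversion, C3).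

**Step 6**
Reactants: 7 (2S,3S)-2,3-epoxygeraniol
Product: 8 (2R,3S)-2,3-epoxy-1-iodo-3,7-dimethyloct-6-ene
Conditions: I2, PPh3, imidazole, CH2Cl2, 0 °C, dark
Reagents that add atoms: iodine, `II`
Why: The Garegg–Samuelsson iodination (an Appel-type SN2 at the primary carbon) should give the epoxy iodide without opening the adjacent trisubstituted epoxide, whose two centres are not involved (the descriptor at C2 changes only because CH2I outranks the epoxide carbon).

**Step 7**
Reactants: 5 (2E,6S)-2,6-dimethyl-1-(phenylsulfonyl)-6-(triethylsilyloxy)octa-2,7-diene; 8 (2R,3S)-2,3-epoxy-1-iodo-3,7-dimethyloct-6-ene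
Product: 10 epoxy sulfone (3S,6E,10S,11S)-10,11-epoxy-3,7,11,15-tetramethyl-8-(phenylsulfonyl)-3-(triethylsilyloxy)hexadeca-1,6,14-triene as both C8 epimers, via lithiated sulfone 9 (not isolated)
Conditions: n-BuLi, THF, −78 °C; then 8, hexamethylphosphoramide, −78 → −20 °C
Reagents that add atoms: none
Why: Alkylation of a sulfone-stabilised allyl anion occurs at the carbon bearing sulfur and so keeps the (E) alkene in place, and the soft carbanion should displace the primary iodide rather than attack the hindered secondary and tertiary epoxide carbons (sulfone alkylation).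

**Step 8**
Reactants: 10 epoxy sulfone
Product: 11 (3S,6E,10S,11S)-10,11-epoxy-3,7,11,15-tetramethyl-3-(triethylsilyloxy)hexadeca-1,6,14-triene
Conditions: Pd(dppp)Cl2 (5 mol%), LiEt3BH, THF, 0 °C
Reagents that add atoms: none
Why: Zerovalent palladium ionises the allylic sulfone to a π-allyl complex that takes up hydride from LiEt3BH at the carbon which carried the sulfonyl group (palladium-catalysed reductive desulfonylation of an allylic sulfone), so that the (E)-6,7-alkene should stay in place, while the hindered trisubstituted epoxide is expected to outlast the short exposure to the hydride at 0 °C.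

**Step 9**
Reactants: 11 (3S,6E,10S,11S)-10,11-epoxy-3,7,11,15-tetramethyl-3-(triethylsilyloxy)hexadeca-1,6,14-triene
Product: 12 (1R,2S,3S,4S)-7-oxabicyclo[2.2.1]heptane with CH3 on C1, CH2CH2C(CH3)(OSiEt3)CH=CH2 (S) on C2, CH3 and CH2CH2CH=C(CH3)2 on C3
Conditions: MeAlCl2 (1.2 equiv), CH2Cl2, −94 °C; Et3N, then aq. NaHCO3
Reagents that add atoms: none
Why: MeAlCl2 binds the epoxide oxygen and weakens the bond to the tertiary carbon C3, which is attacked from the rear by C2 of the (E)-trisubstituted alkene in a 6-endo closure of the carbocycle through a chair transition state, leaving a tertiary cation at C1. The aluminium alkoxide on C4 then reaches C1 across the ring through a boat conformer and closes the oxolane O7–C1–C6–C5–C4 (a five-membered, formally 5-exo capture), which completes the 7-oxabicyclo[2.2.1]heptane and releases the Lewis acid. The closest known reaction type is the Lewis-acid-promoted epoxide-initiated cation–olefin (polyene) cyclisation in which the epoxide-derived oxygen ends the cascade as a bridging ether. C4 is carried over unchanged from the Sharpless epoxide, C3 is set by inversion at the epoxide carbon (CH3 on the O7 face, chain B opposite), C2 by the (E) alkene geometry in the chair (chain A equatorial, on the O7 face and trans to chain B), and C1 by the bridge, which can span only one face. The step needs the epoxide to react in preference to the tertiary allylic silyl ether, and the C1 cation to be taken by oxygen rather than to lose a proton or be intercepted by the prenyl alkene of chain B. The higher Lewis basicity and strain of the epoxide, the steric shielding of the silyl ether oxygen, the tertiary nature of every cationic centre, the five-atom reach of the alkoxide and the very low temperature should secure this.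

**Step 10**
Reactants: 12 oxabicycle with prenyl chain B
Product: 13 oxabicycle as 12 with chain B = CH2CH2–[(2R)-3,3-dimethyloxiran-2-yl]
Conditions: 1,2:4,5-di-O-isopropylidene-β-D-erythro-2,3-hexodiulo-2,6-pyranose (Shi ketone from D-fructose, 0.3 equiv), Oxone (2KHSO5·KHSO4·K2SO4), K2CO3, Bu4NHSO4, MeCN–CH2(OMe)2–aq. Na2B4O7 buffer (pH 10.5), 0 °C
Reagents that add atoms: potassium peroxymonosulfate, `[K+].[O-]S(=O)(=O)OO`
Why: The Shi epoxidation (chiral dioxirane, spiro transition state) should attack only the electron-rich trisubstituted alkene and not the hindered vinyl group, and the D-fructose-derived ketone fixes the new CH centre as R by reagent control, the ring stereocentres being too remote to interfere.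

**Step 11**
Reactants: 13 epoxide
Product: 14 bromohydrin, as 12 with chain B = CH2CH2–CH(Br)–C(CH3)2OH, S at CHBr
Conditions: Li2NiBr4 (0.4 M in THF), THF, 0 °C → rt; pH 7 buffer
Reagents that add atoms: dilithium tetrabromonickelate, `[Li+].[Li+].Br[Ni-2](Br)(Br)Br`
Why: Li2NiBr4 is a source of soft bromide that opens epoxides in an SN2 manner at the less substituted carbon (epoxide to bromohydrin), so that bromide should enter at the secondary carbon with inversion (R epoxide to S bromide) and leave the tertiary alcohol in place.

**Step 12**
Reactants: 14 bromohydrin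
Product: 15 O-triethylsilyl derivative of the target, as 12 with chain B = CH2CH2–CH(Br)–C(CH3)2Cl, S at CHBr
Conditions: 1-chloro-N,N,2-trimethylprop-1-en-1-amine, CH2Cl2, 0 °C → rt
Reagents that add atoms: 1-chloro-N,N,2-trimethylprop-1-en-1-amine (Ghosez reagent), `CC(C)=C(Cl)N(C)C`
Why: Deoxychlorination of the tertiary alcohol with the α-chloroenamine runs under neutral conditions through an alkoxyiminium ion whose departure is assisted by the neighbouring bromine, and chloride then opens the bromonium ion at the tertiary carbon (neighbouring-group participation), so that the C–Br bond and its S configuration should stay untouched and the acid-sensitive silyl ether should survive.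

**Step 13**
Reactants: 15 O-triethylsilyl derivative of the target
Product: 16 target
Conditions: HF·pyridine, pyridine, THF, 0 °C → rt
Reagents that add atoms: none
Why: Fluoride-driven cleavage of the Si–O bond (desilylation) under buffered, non-basic conditions should free the tertiary allylic alcohol without E2 loss of HBr or HCl from the bromochloride and without ionising the allylic carbinol.

## Compound list

```
1 | (S)-linalool, (3S)-3,7-dimethylocta-1,6-dien-3-ol | C=C[C@@](C)(O)CCC=C(C)C | starting material
2 | (3S)-3,7-dimethyl-3-(triethylsilyloxy)octa-1,6-diene | C=C[C@@](C)(O[Si](CC)(CC)CC)CCC=C(C)C | intermediate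
3 | (2E,6S)-2,6-dimethyl-6-(triethylsilyloxy)octa-2,7-dien-1-ol | C=C[C@@](C)(O[Si](CC)(CC)CC)CC/C=C(\C)CO | intermediate
4 | (2E,6S)-1-bromo-2,6-dimethyl-6-(triethylsilyloxy)octa-2,7-diene | C=C[C@@](C)(O[Si](CC)(CC)CC)CC/C=C(\C)CBr | intermediate
5 | (2E,6S)-2,6-dimethyl-1-(phenylsulfonyl)-6-(triethylsilyloxy)octa-2,7-diene | C=C[C@@](C)(O[Si](CC)(CC)CC)CC/C=C(\C)CS(=O)(=O)c1ccccc1 | intermediate
6 | geraniol, (2E)-3,7-dimethylocta-2,6-dien-1-ol | CC(C)=CCC/C(C)=C/CO | starting material
7 | (2S,3S)-2,3-epoxygeraniol | OC[C@@H]1O[C@@]1(C)CCC=C(C)C | intermediate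
8 | (2R,3S)-2,3-epoxy-1-iodo-3,7-dimethyloct-6-ene (same spatial arrangement as 7) | IC[C@@H]1O[C@@]1(C)CCC=C(C)C | intermediate
9 | lithiated sulfone, C1-lithio derivative of 5 | C=C[C@@](C)(O[Si](CC)(CC)CC)CC/C=C(\C)C([Li])S(=O)(=O)c1ccccc1 | intermediate (not isolated)
10 | (3S,6E,10S,11S)-10,11-epoxy-3,7,11,15-tetramethyl-8-(phenylsulfonyl)-3-(triethylsilyloxy)hexadeca-1,6,14-triene, both C8 epimers | C=C[C@@](C)(O[Si](CC)(CC)CC)CC/C=C(\C)C(C[C@@H]1O[C@@]1(C)CCC=C(C)C)S(=O)(=O)c1ccccc1 | intermediate
11 | (3S,6E,10S,11S)-10,11-epoxy-3,7,11,15-tetramethyl-3-(triethylsilyloxy)hexadeca-1,6,14-triene | C=C[C@@](C)(O[Si](CC)(CC)CC)CC/C=C(\C)CC[C@@H]1O[C@@]1(C)CCC=C(C)C | intermediate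
12 | (1R,2S,3S,4S)-1,3-dimethyl-3-(4-methylpent-3-en-1-yl)-2-[(3S)-3-methyl-3-(triethylsilyloxy)pent-4-en-1-yl]-7-oxabicyclo[2.2.1]heptane | C=C[C@@](C)(O[Si](CC)(CC)CC)CC[C@H]1[C@](C)(CCC=C(C)C)[C@@H]2CC[C@@]1(C)O2 | intermediate
13 | 12 with chain B = 2-[(2R)-3,3-dimethyloxiran-2-yl]ethyl | C=C[C@@](C)(O[Si](CC)(CC)CC)CC[C@H]1[C@](C)(CC[C@H]3OC3(C)C)[C@@H]2CC[C@@]1(C)O2 | intermediate
14 | 12 with chain B = (3S)-3-bromo-4-hydroxy-4-methylpentyl | C=C[C@@](C)(O[Si](CC)(CC)CC)CC[C@H]1[C@](C)(CC[C@H](Br)C(C)(C)O)[C@@H]2CC[C@@]1(C)O2 | intermediate
15 | 12 with chain B = (3S)-3-bromo-4-chloro-4-methylpentyl | C=C[C@@](C)(O[Si](CC)(CC)CC)CC[C@H]1[C@](C)(CC[C@H](Br)C(C)(C)Cl)[C@@H]2CC[C@@]1(C)O2 | intermediate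
16 | (3S)-5-[(1R,2S,3S,4S)-3-[(3S)-3-bromo-4-chloro-4-methylpentyl]-1,3-dimethyl-7-oxabicyclo[2.2.1]heptan-2-yl]-3-methylpent-1-en-3-ol | C=C[C@@](C)(O)CC[C@H]1[C@](C)(CC[C@H](Br)C(C)(C)Cl)[C@@H]2CC[C@@]1(C)O2 | target
```

## Step count and risks

Total: 13 steps. Longest linear sequence: 11 steps (steps 1–4 and 7–13 from (S)-linalool); steps 5–6 form the second branch from geraniol.

**Steps most likely to fail**

1. **Step 9.** The cascade may be diverted by proton loss from the C1 cation before the alkoxide reaches it, by hydride shift in the opened epoxide to a ketone, by capture of the cation by the prenyl alkene, or by ionisation of the tertiary allylic silyl ether. The fallback sets out from 11 and returns at 12, and it makes the two bonds in separate steps. Trivalent titanium (Cp2TiCl, from Cp2TiCl2 and Mn dust, THF, rt) opens the epoxide homolytically at C3, the tertiary radical closes the six-membered ring 6-endo onto C2, and β-hydride loss from the C1–titanium species should give the exocyclic alkenol F1 without any acid. Iodoetherification (I2, NaHCO3, MeCN, 0 °C) then forms C1–O7 and gives the iodomethyl ether F2, and Bu3SnH with azobisisobutyronitrile reduces CH2I to the C1 methyl group of 12. The price is that C3 then rests on the chair preference of the larger chain B for the equatorial site and no longer on inversion, so a C3 epimer may have to be separated.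

2. **Step 11.** Bromide may attack the tertiary epoxide carbon (loss of regioselectivity), or the Lewis-acidic medium may trigger rearrangement of the epoxide to a ketone. The fallback sets out from 13 and returns at 15, and it reverses the order in which the halogens enter. TiCl4 (CH2Cl2, −78 °C) should open 13 in the Markovnikov sense to the chlorohydrin F3 (chloride on the tertiary carbon, R-configured secondary alcohol retained). An Appel bromination (CBr4, PPh3, CH2Cl2) then replaces the hydroxyl by bromide with inversion and gives the S bromide 15 directly, so that steps 11 and 12 are both bypassed.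

3. **Step 12.** The activated tertiary alcohol may lose a proton (elimination towards an isopropenyl group), or the bromonium ion may pass its bromine to another alkene and so erode the configuration at the CHBr carbon. The fallback sets out from 12 and returns at 15, and it gives up reagent control. BrCl is added to the prenyl alkene with tetrabutylammonium dichlorobromate (Bu4NBrCl2, CH2Cl2, −78 °C); Markovnikov opening of the bromonium ion by chloride gives the right constitution, and the S bromide 15 would be separated by HPLC from the R-bromo epimer F4.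

## Further compounds

```
F1 | step 9 | exocyclic alkenol: (2R,3S,4S)-configured ring as in 12 with C4–OH free and C1=CH2 in place of the C1–O7 bond | C=C[C@@](C)(O[Si](CC)(CC)CC)CC[C@H]1[C@](C)(CCC=C(C)C)[C@@H](O)CCC1=C
F2 | step 9 | iodomethyl ether: 12 with CH2I in place of the C1 methyl group | C=C[C@@](C)(O[Si](CC)(CC)CC)CC[C@H]1[C@](C)(CCC=C(C)C)[C@@H]2CC[C@@]1(CI)O2
F3 | step 11 | chlorohydrin: 12 with chain B = (3R)-4-chloro-3-hydroxy-4-methylpentyl | C=C[C@@](C)(O[Si](CC)(CC)CC)CC[C@H]1[C@](C)(CC[C@@H](O)C(C)(C)Cl)[C@@H]2CC[C@@]1(C)O2
F4 | step 12 | R-bromo epimer of 15: 12 with chain B = (3R)-3-bromo-4-chloro-4-methylpentyl | C=C[C@@](C)(O[Si](CC)(CC)CC)CC[C@H]1[C@](C)(CC[C@@H](Br)C(C)(C)Cl)[C@@H]2CC[C@@]1(C)O2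
```
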